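**Strategy.** The butanoyl-bearing trione ring (ring A: C1 carbonyl, C2 bridge-bearing carbon, C3 enol carbon, C4 CMe2, C5 enol carbon, C6 acyl-bearing carbon) is disconnected as a double Claisen [4+2] union. In the key step the dianion of methyl 4-methyl-3-oxopentanoate (C1–C6–C5–C4) is acylated at C4 by a propanoate ester hanging from the finished propanoyl ring B (bond C3–C4), and the new ketone enolate closes onto the keto ester (bond C1–C2). It exploits the 1,3,5-oxygen pattern and the quaternary C4 of ring A. Since C3–C2–CH2–C2'–C3' through both rings is a glutarate chain, ring B arises likewise from dimethyl glutarate.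

Key step: step 3

Remark: the target has no stereocentre. Each trione ring is written in the dienol–enone tautomer of the target SMILES, and these tautomers are in rapid equilibrium.

**Step 1**
Reactants: 1 methyl 4-methyl-3-oxopentanoate; 2 dimethyl pentanedioate (dimethyl glutarate)
Product: 5 methyl 3-(2,4-dihydroxy-3,3-dimethyl-6-oxocyclohexa-1,4-dien-1-yl)propanoate, via sodium lithium dienediolate 3 (not isolated), via acyclic diketo diester 4 (not isolated)
Conditions: 1, NaH, THF, 0 °C; n-BuLi, 0 °C; added to 2 (5 equiv), THF, −78 °C to 50 °C; aq. HCl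
Reagents that add atoms: none
Why: The γ-carbon of β-keto ester dianion 3 should be acylated by one ester group of 2 (acylation of β-keto ester dianions by esters) and the methoxide set free should then mediate a Dieckmann condensation of the ketone α-carbon onto the keto ester, the excess of 2 confining the reaction to one end of the diester; no stereocentre is formed.

**Step 2**
Reactants: 5 methyl 3-(2,4-dihydroxy-3,3-dimethyl-6-oxocyclohexa-1,4-dien-1-yl)propanoate; 6 propanoic acid
Product: 8 methyl 3-(2,4-dihydroxy-3,3-dimethyl-6-oxo-5-propanoylcyclohexa-1,4-dien-1-yl)propanoate, via enol propanoate 7 (not isolated)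
Conditions: DCC, DMAP (1.2 equiv), CH2Cl2, 0 °C to rt; aq. HCl wash
Reagents that add atoms: none
Why: Steglich O-acylation of the vinylogous acid should give enol ester 7, and DMAP-mediated O-to-C acyl migration (the standard entry to 2-acylcyclohexane-1,3-diones) should move the propanoyl group to C5 of the ring, its only hydrogen-bearing carbon, where the product is held as a chelated enol.

**Step 3**
Reactants: 8 methyl 3-(2,4-dihydroxy-3,3-dimethyl-6-oxo-5-propanoylcyclohexa-1,4-dien-1-yl)propanoate; 1 methyl 4-methyl-3-oxopentanoate
Product: 11 2-[(2,4-dihydroxy-3,3-dimethyl-6-oxocyclohexa-1,4-dien-1-yl)methyl]-3,5-dihydroxy-4,4-dimethyl-6-propanoylcyclohexa-2,5-dien-1-one, via dilithium dienediolate 9 (not isolated), via acyclic diketo ester 10 (not isolated)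
Conditions: 1 (3 equiv), LiN(i-Pr)2 (6 equiv), THF, −78 to 0 °C; 8 (pre-treated with LiN(i-Pr)2, 2 equiv, THF, −78 °C) added at −78 °C, then to 40 °C; aq. HCl
Reagents that add atoms: none
Why: The tertiary γ-carbanion of 9 (C4) should add to the side-chain ester carbonyl of 8 (C3), whose ring B is masked as its dilithium salt, and lose methoxide to give 10; excess 9 then deprotonates C2 of the new ketone, and this enolate attacks the keto ester carbonyl C1 with loss of methoxide, the delocalised trione anion driving both Claisen events. The closest known reactions are the acylation of β-keto ester dianions by esters and the Dieckmann-type closure of 4,4-dialkyl-3,5-dioxo esters to cyclohexane-1,3,5-triones of the syncarpic acid type, here run as one formal [4+2] annulation. Ring A closes in a 6-(enolendo)-exo-trig mode. No stereocentre arises, because every ring carbon is trigonal or carries two methyl groups. The step needs γ- over α-attack of 9 (secured by the higher charge density at the γ-carbon), attack at the ester and not at ring B (secured by the prior double deprotonation of 8), and closure through C2 only (secured by the quaternary C4, which leaves C2 as the sole enolisable position that reaches C1 through a six-membered ring). The amide-derived all-lithium medium is chosen because lithium polyanions should stay in solution in THF better than mixed sodium salts.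

**Step 4**
Reactants: 11 2-[(2,4-dihydroxy-3,3-dimethyl-6-oxocyclohexa-1,4-dien-1-yl)methyl]-3,5-dihydroxy-4,4-dimethyl-6-propanoylcyclohexa-2,5-dien-1-one; 12 butanoic acid
Product: 14 6-butanoyl-2-[(2,4-dihydroxy-3,3-dimethyl-6-oxo-5-propanoylcyclohexa-1,4-dien-1-yl)methyl]-3,5-dihydroxy-4,4-dimethylcyclohexa-2,5-dien-1-one, via enol butanoate 13 (not isolated)
Conditions: DCC, DMAP (2 equiv), CH2Cl2, 0 °C to rt; aq. HCl wash
Reagents that add atoms: none
Why: The same Steglich O-acylation and DMAP-mediated O-to-C acyl migration should place the butanoyl group on C6 of ring A, the only ring carbon of 11 that still carries hydrogen, while any enol ester formed on the fully substituted ring B cannot migrate to carbon and should hand its acyl group back to DMAP.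

**Compound list**

1 | methyl 4-methyl-3-oxopentanoate | COC(=O)CC(=O)C(C)C | starting material
2 | dimethyl pentanedioate (dimethyl glutarate) | COC(=O)CCCC(=O)OC | starting material
3 | sodium lithium 1-methoxy-4-methylpenta-1,3-diene-1,3-bis(olate) (sodium lithium dianion of 1) | [Na+].[Li+].COC([O-])=CC([O-])=C(C)C | intermediate (not isolated)
4 | dimethyl 4,4-dimethyl-3,5-dioxononanedioate | COC(=O)CC(=O)C(C)(C)C(=O)CCCC(=O)OC | intermediate (not isolated)
5 | methyl 3-(2,4-dihydroxy-3,3-dimethyl-6-oxocyclohexa-1,4-dien-1-yl)propanoate | COC(=O)CCC1=C(O)C(C)(C)C(O)=CC1=O | intermediate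
6 | propanoic acid | CCC(=O)O | starting material
7 | methyl 3-[2-hydroxy-3,3-dimethyl-6-oxo-4-(propanoyloxy)cyclohexa-1,4-dien-1-yl]propanoate | COC(=O)CCC1=C(O)C(C)(C)C(OC(=O)CC)=CC1=O | intermediate (not isolated)
8 | methyl 3-(2,4-dihydroxy-3,3-dimethyl-6-oxo-5-propanoylcyclohexa-1,4-dien-1-yl)propanoate | COC(=O)CCC1=C(O)C(C)(C)C(O)=C(C(=O)CC)C1=O | intermediate
9 | dilithium 1-methoxy-4-methylpenta-1,3-diene-1,3-bis(olate) (dilithium dianion of 1) | [Li+].[Li+].COC([O-])=CC([O-])=C(C)C | intermediate (not isolated)
10 | methyl 7-(2,4-dihydroxy-3,3-dimethyl-6-oxo-5-propanoylcyclohexa-1,4-dien-1-yl)-4,4-dimethyl-3,5-dioxoheptanoate | COC(=O)CC(=O)C(C)(C)C(=O)CCC1=C(O)C(C)(C)C(O)=C(C(=O)CC)C1=O | intermediate (not isolated)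
11 | 2-[(2,4-dihydroxy-3,3-dimethyl-6-oxocyclohexa-1,4-dien-1-yl)methyl]-3,5-dihydroxy-4,4-dimethyl-6-propanoylcyclohexa-2,5-dien-1-one | CCC(=O)C1=C(O)C(C)(C)C(O)=C(CC2=C(O)C(C)(C)C(O)=CC2=O)C1=O | intermediate
12 | butanoic acid | CCCC(=O)O | starting material
13 | 4-[(2,4-dihydroxy-3,3-dimethyl-6-oxo-5-propanoylcyclohexa-1,4-dien-1-yl)methyl]-5-hydroxy-6,6-dimethyl-3-oxocyclohexa-1,4-dien-1-yl butanoate | CCCC(=O)OC1=CC(=O)C(CC2=C(O)C(C)(C)C(O)=C(C(=O)CC)C2=O)=C(O)C1(C)C | intermediate (not isolated)
14 | 6-butanoyl-2-[(2,4-dihydroxy-3,3-dimethyl-6-oxo-5-propanoylcyclohexa-1,4-dien-1-yl)methyl]-3,5-dihydroxy-4,4-dimethylcyclohexa-2,5-dien-1-one | CCCC(=O)C1=C(O)C(C)(C)C(O)=C(CC2=C(O)C(C)(C)C(O)=C(C(=O)CC)C2=O)C1=O | target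

**Total step count:** 4
**Longest linear sequence:** 4 steps

**Steps most likely to fail**

1. Step 3 (key step). The hindered tertiary carbanion of 9 may take a proton from the α-CH2 of the ester of 8 instead of adding to its carbonyl group. The polyanionic intermediates may still be sluggish or poorly soluble. Once ring A exists, retro-Michael scission of the methylene bridge in the polyanion may scramble the two halves into symmetrical dimers. The fallback closes ring A before the fragments are joined. It sets out from 1: dianion 3, made as in step 1, is condensed with an excess of methyl acetate under the conditions of step 1, so that the same two ring bonds form on an ester that carries no acidic ring. This should give, through methyl 4,4-dimethyl-3,5-dioxohexanoate F1 (not isolated), the parent trione 3,5-dihydroxy-4,4-dimethylcyclohexa-2,5-dien-1-one F2. One portion of F2 is propanoylated with 6 (DCC, DMAP) through 5-hydroxy-6,6-dimethyl-3-oxocyclohexa-1,4-dien-1-yl propanoate F3 (not isolated) to 3,5-dihydroxy-4,4-dimethyl-2-propanoylcyclohexa-2,5-dien-1-one F4. Treatment of F4 with dimethylmethylideneammonium iodide should give the Mannich base 2-[(dimethylamino)methyl]-3,5-dihydroxy-4,4-dimethyl-6-propanoylcyclohexa-2,5-dien-1-one F5. Heating F5 with an excess of F2 in dioxane at 80 °C should release dimethylamine, and Michael addition of F2 to the resulting methylene trione comes back to the route at 11, before step 4.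

2. Step 1. A second annulation at the remaining ester group of the product may compete, and proton transfer from the α-CH2 groups of 2 to the carbanion may outrun carbonyl addition. The fallback replaces the diester by a desymmetrised acyl donor and separates acylation from ring closure. It sets out from 1: dianion 3, made as in step 1, is acylated at −78 °C with glutaric anhydride (O=C1CCCC(=O)O1), which can react only once and is far more electrophilic than an ester, to give 9-methoxy-6,6-dimethyl-5,7,9-trioxononanoic acid F6. Fischer esterification (MeOH, catalytic H2SO4) comes back to the route at 4, now isolated, which KOt-Bu in THF should close to 5.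

3. Step 4. The O-to-C acyl migration may stall at the enol ester stage, O-acylation of the ring B enols may consume the reagent, and the basic DMAP medium may promote scrambling of the methylene bridge. The fallback replaces the base-mediated acyl migration by a direct electrophilic C-acylation under Lewis acid (Friedel–Crafts type). It sets out from 11, which is treated with butanoyl chloride and AlCl3 in nitrobenzene at 0 °C to rt, followed by aqueous HCl, and comes back to the route at 14; no new compound is made on the way.

**Further compounds**

F1 | step 3 | methyl 4,4-dimethyl-3,5-dioxohexanoate (not isolated) | COC(=O)CC(=O)C(C)(C)C(C)=O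
F2 | step 3 | 3,5-dihydroxy-4,4-dimethylcyclohexa-2,5-dien-1-one | CC1(C)C(O)=CC(=O)C=C1O
F3 | step 3 | 5-hydroxy-6,6-dimethyl-3-oxocyclohexa-1,4-dien-1-yl propanoate (not isolated) | CCC(=O)OC1=CC(=O)C=C(O)C1(C)C
F4 | step 3 | 3,5-dihydroxy-4,4-dimethyl-2-propanoylcyclohexa-2,5-dien-1-one | CCC(=O)C1=C(O)C(C)(C)C(O)=CC1=O
F5 | step 3 | 2-[(dimethylamino)methyl]-3,5-dihydroxy-4,4-dimethyl-6-propanoylcyclohexa-2,5-dien-1-one | CCC(=O)C1=C(O)C(C)(C)C(O)=C(CN(C)C)C1=O
F6 | step 1 | 9-methoxy-6,6-dimethyl-5,7,9-trioxononanoic acid | COC(=O)CC(=O)C(C)(C)C(=O)CCCC(=O)O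
F0 | step 4 | none | none
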